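**Retrosynthetic overview**

1. Target (R)-12 ⇐ leuco triol 11 by dehydrogenation of ring A. The quinone ring is a bought hydroquinone ring, so ring B is the only ring formed (last, in step 5).
2. Ring B ⇐ Friedel–Crafts closure of a masked aldehyde carbon (as a methyl oxocarbenium) of an acyl-hydroquinone onto the hydroquinone ortho carbon. This is the same C–aryl bond that closes 3''-oxo-geranylhydroquinone in shikonin biosynthesis. The oxocarbenium OMe becomes 8-OMe and the aryl ketone becomes 5-OH.
3. The cis keto-acetal ⇐ a 2-(hydroquinonyl)furan, unmasked by an internal redox step: the derived furylquinone oxidises its own furan in MeOH.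
4. Furyl–hydroquinone bond ⇐ C5-selective C–H borylation/Suzuki coupling of a 3-substituted furan with bromohydroquinone.
5. Stereocentre and ester are set first: asymmetric allylboration of furan-3-carbaldehyde, Steglich senecioylation, cross-metathesis to the prenyl group.

Assumption: (R)-TRIP shows its usual sense with furan-3-carbaldehyde (Re-face allyl transfer, as in benzaldehyde → (R)-1-phenylbut-3-en-1-ol); if the sense is reversed, (S)-TRIP is used.

**Route**

Step 1
Reactants: 1 furan-3-carbaldehyde
Product: 3 (R)-1-(furan-3-yl)but-3-en-1-ol, via O-boryl ether 2 (not isolated)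
Conditions: allylB(pin) (1.2 equiv), (R)-TRIP (5 mol%), toluene, −30 °C; aq NaHCO3 work-up
Reagents that add atoms: allylboronic acid pinacol ester, C=CCB1OC(C)(C)C(C)(C)O1
Why: Chiral-phosphoric-acid-catalysed allylboration through a closed chair transition state; the catalyst directs allyl to the Re face of the aryl aldehyde, which gives the (R)-carbinol (O > furyl > allyl > H).

Step 2
Reactants: 3 (R)-1-(furan-3-yl)but-3-en-1-ol
Product: 4 (R)-1-(furan-3-yl)but-3-en-1-yl 3-methylbut-2-enoate
Conditions: 3-methylbut-2-enoic acid (1.3 equiv), DCC (1.3 equiv), DMAP (0.1 equiv), CH2Cl2, 0 °C → rt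
Reagents that add atoms: 3-methylbut-2-enoic acid, CC(C)=CC(=O)O
Why: Steglich esterification; carbodiimide activation avoids the vinylketene/deconjugation pathway of senecioyl chloride with amine bases and does not touch the stereocentre.

Step 3
Reactants: 4 (R)-1-(furan-3-yl)but-3-en-1-yl 3-methylbut-2-enoate
Product: 5 (R)-1-(furan-3-yl)-4-methylpent-3-en-1-yl 3-methylbut-2-enoate
Conditions: Grubbs II (3 mol%), 2-methyl-2-butene/CH2Cl2 (1:1), 40 °C, sealed tube
Reagents that add atoms: 2-methyl-2-butene, CC=C(C)C
Why: Olefin cross-metathesis with 2-methyl-2-butene as isobutylene surrogate converts the terminal vinyl into the prenyl terminus; the trisubstituted enoate and the furan are inert to the Ru carbene.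

Step 4
Reactants: 5 (R)-1-(furan-3-yl)-4-methylpent-3-en-1-yl 3-methylbut-2-enoate; 6 2-bromobenzene-1,4-diol
Product: 8 (R)-1-[5-(2,5-dihydroxyphenyl)furan-3-yl]-4-methylpent-3-en-1-yl 3-methylbut-2-enoate, via furyl boronate 7 (not isolated)
Conditions: [Ir(OMe)(cod)]2 (1.5 mol%), dtbpy (3 mol%), B2pin2 (1.0 equiv), THF, 40 °C; then 6 (1.2 equiv), XPhos Pd G3 (3 mol%), degassed aq K3PO4, 40 °C; work-up under N2
Reagents that add atoms: bis(pinacolato)diboron, CC1(C)OB(B2OC(C)(C)C(C)(C)O2)OC1(C)C (its Bpin group is carried only in 7 and leaves again in the coupling)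
Why: Sterically governed Ir-catalysed C–H borylation takes the furan α-position remote from the branched 3-substituent (C5), and the sensitive 2-furyl boronate is consumed at once in a fast Suzuki–Miyaura coupling that tolerates free phenols.

Step 5
Reactants: 8 (R)-1-[5-(2,5-dihydroxyphenyl)furan-3-yl]-4-methylpent-3-en-1-yl 3-methylbut-2-enoate
Product: 12 (R)-1-(4-hydroxy-1-methoxy-5,8-dioxo-5,8-dihydronaphthalen-2-yl)-4-methylpent-3-en-1-yl 3-methylbut-2-enoate, via furylquinone 9 (not isolated), via dimethoxydihydrofuran 10 (not isolated), via leuco triol 11 (not isolated)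
Conditions: p-chloranil (2.2 equiv), CSA (0.3 equiv), MeOH (20 equiv), anhydrous CH2Cl2, 0 °C → rt, N2, dark
Reagents that add atoms: methanol, CO
Why: Proposed new method: chloranil dehydrogenates 8 to the push–pull furylquinone 9, whose protonated form is an extended oxocarbenium that takes MeOH at the free furan α-carbon (vinylogous 1,8-addition) and a second MeOH at the resulting o-quinone-methide carbon, so the quinone itself oxidises the furan to the 2,5-dimethoxy-2,5-dihydrofuran 10 (Clauson-Kaas oxidation level; hydroquinone aromatisation outweighs the lost furan aromaticity); acid then opens the aryl ketal to the (Z)-aryl ketone/methyl oxocarbenium, which closes ring B by Friedel–Crafts attack of the hydroquinone ortho carbon (phenolic oxa-Pictet–Spengler/Bradsher-type cyclisation, the laboratory counterpart of the 3''-oxo-geranylhydroquinone ring closure), the 4-methoxy-4H-naphthalen-1-one tautomerises to 11 with OMe on the former aldehyde carbon and OH on the former ketone carbon (the same collapse seen for aryne–2-methoxyfuran adducts to 4-methoxy-1-naphthols), and the second equivalent of chloranil dehydrogenates ring A; the stereocentre is a spectator, kept from ionising by the weak acid and by immediate oxidation to the electron-poor quinone.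

**Compound list**

1 | furan-3-carbaldehyde | O=Cc1ccoc1 | starting material
2 | (R)-2-[1-(furan-3-yl)but-3-en-1-yloxy]-4,4,5,5-tetramethyl-1,3,2-dioxaborolane | C=CC[C@@H](OB1OC(C)(C)C(C)(C)O1)c1ccoc1 | intermediate
3 | (R)-1-(furan-3-yl)but-3-en-1-ol | C=CC[C@@H](O)c1ccoc1 | intermediate
4 | (R)-1-(furan-3-yl)but-3-en-1-yl 3-methylbut-2-enoate | C=CC[C@@H](OC(=O)C=C(C)C)c1ccoc1 | intermediate
5 | (R)-1-(furan-3-yl)-4-methylpent-3-en-1-yl 3-methylbut-2-enoate | CC(C)=CC[C@@H](OC(=O)C=C(C)C)c1ccoc1 | intermediate
6 | 2-bromobenzene-1,4-diol (bromohydroquinone) | Oc1ccc(O)c(Br)c1 | starting material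
7 | (R)-4-methyl-1-[5-(4,4,5,5-tetramethyl-1,3,2-dioxaborolan-2-yl)furan-3-yl]pent-3-en-1-yl 3-methylbut-2-enoate | CC(C)=CC[C@@H](OC(=O)C=C(C)C)c1coc(B2OC(C)(C)C(C)(C)O2)c1 | intermediate
8 | (R)-1-[5-(2,5-dihydroxyphenyl)furan-3-yl]-4-methylpent-3-en-1-yl 3-methylbut-2-enoate | CC(C)=CC[C@@H](OC(=O)C=C(C)C)c1coc(-c2cc(O)ccc2O)c1 | intermediate
9 | (R)-1-[5-(3,6-dioxocyclohexa-1,4-dien-1-yl)furan-3-yl]-4-methylpent-3-en-1-yl 3-methylbut-2-enoate | CC(C)=CC[C@@H](OC(=O)C=C(C)C)c1coc(C2=CC(=O)C=CC2=O)c1 | intermediate
10 | (1R)-1-[5-(2,5-dihydroxyphenyl)-2,5-dimethoxy-2,5-dihydrofuran-3-yl]-4-methylpent-3-en-1-yl 3-methylbut-2-enoate (mixture of epimers at both acetal carbons) | CC(C)=CC[C@@H](OC(=O)C=C(C)C)C1=CC(OC)(c2cc(O)ccc2O)OC1OC | intermediate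
11 | (R)-4-methyl-1-(4,5,8-trihydroxy-1-methoxynaphthalen-2-yl)pent-3-en-1-yl 3-methylbut-2-enoate | COc1c([C@@H](CC=C(C)C)OC(=O)C=C(C)C)cc(O)c2c(O)ccc(O)c12 | intermediate
12 | (R)-1-(4-hydroxy-1-methoxy-5,8-dioxo-5,8-dihydronaphthalen-2-yl)-4-methylpent-3-en-1-yl 3-methylbut-2-enoate | COc1c([C@@H](CC=C(C)C)OC(=O)C=C(C)C)cc(O)c2c1C(=O)C=CC2=O | target

**Step count and risks**

Total step count: 5. Longest linear sequence: 5 steps (1 → 12); the route is linear, with 6 entering at step 4.

The three steps most likely to fail:

Step 5 (the ring-forming cascade). The risks are MeOH adding to the quinone ring instead of the furan terminus, slow ring closure ortho to the acyl group, ionisation of the allylic/benzylic ester (racemisation), and over-methylation through a ketal pathway. The fallback sets out from 8 and comes back at 12. It oxidises the furan with an external oxidant while ring A is protected. 8 is silylated (TBSCl, imidazole, DMF) to the bis(tert-butyldimethylsilyl) ether F1. Sensitised photo-oxygenation (O2, rose bengal, hν, MeOH/CH2Cl2, −78 °C, then Me2S) opens the furan to the (Z)-keto-enal F2. HF·pyridine in MeOH/THF then removes the silyl groups, forms the methyl oxocarbenium and closes ring B to 11, which chloranil (1.1 equiv) dehydrogenates to 12.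

Step 4 (one-pot borylation/Suzuki). The risks are protodeboronation of the 2-furyl boronate, air oxidation of the hydroquinone under base, and partial ester hydrolysis. The fallback sets out from 5 and comes back at 9. It replaces the cross-coupling by a Friedel–Crafts-type conjugate addition of the furan C5–H to p-benzoquinone (3 equiv, Sc(OTf)3 5 mol%, MeCN, 0 °C). C5 attack is favoured by the branched, inductively deactivating 3-substituent, and excess quinone oxidises the adduct 8 in the flask to 9. Step 5 is then run from 9 with 1.1 equiv chloranil. This fallback makes no compound outside the list: none F0.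

Step 1 (enantioselectivity). The small, electron-rich heteroaryl aldehyde may give lower ee or a competing uncatalysed background reaction. The fallback sets out from 1 and comes back at 3. It replaces asymmetric induction by resolution. Barbier allylation (Zn, allyl bromide, THF/aq NH4Cl) gives racemic 1-(furan-3-yl)but-3-en-1-ol F3. Lipase-catalysed acylation (Burkholderia cepacia lipase, vinyl acetate, MTBE) converts the (R)-alcohol to (R)-1-(furan-3-yl)but-3-en-1-yl acetate F4, which is separated from the (S)-alcohol. K2CO3/MeOH then returns 3.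

**Further compounds**

F1 | step 5 | (R)-1-{5-[2,5-bis(tert-butyldimethylsilyloxy)phenyl]furan-3-yl}-4-methylpent-3-en-1-yl 3-methylbut-2-enoate | CC(C)=CC[C@@H](OC(=O)C=C(C)C)c1coc(-c2cc(O[Si](C)(C)C(C)(C)C)ccc2O[Si](C)(C)C(C)(C)C)c1
F2 | step 5 | (R,Z)-1-[2,5-bis(tert-butyldimethylsilyloxy)phenyl]-3-formyl-7-methyl-1-oxoocta-2,6-dien-4-yl 3-methylbut-2-enoate | O=C/C(=C\C(=O)c1cc(O[Si](C)(C)C(C)(C)C)ccc1O[Si](C)(C)C(C)(C)C)[C@@H](CC=C(C)C)OC(=O)C=C(C)C
F0 | step 4 | none | none
F3 | step 1 | rac-1-(furan-3-yl)but-3-en-1-ol | C=CCC(O)c1ccoc1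
F4 | step 1 | (R)-1-(furan-3-yl)but-3-en-1-yl acetate | C=CC[C@@H](OC(C)=O)c1ccoc1
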